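Let us count in one unit, the exposure: the natural logarithm of one over the fraction of substrate left. We follow one substrate molecule. Its chances of surviving successive moments multiply, so exposures add, and we take each moment's exposure as proportional to the partner and the free catalyst then present. With substrate at 20 mM and free catalyst at 5 mol% held fixed, runs should therefore share one quantity, the exposure per equivalent of partner at a given time. The birch run gives 0.280 at 2.50 min.

| setting | oak | birch | elm | flask |
|---|---|---|---|---|
| substrate | 20 mM | 20 mM | 10 mM | 20 mM |
| coupling partner | 1.5 equiv | 2.2 equiv | 3 equiv | 3.00 equiv |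
| free catalyst | 5 mol% | 5 mol% | 5 mol% | 5 mol% |
| remark | run made earlier | run made earlier | run made earlier |  |
| time |  |  |  | 4.0 min |

| run | time / min | target / % | substrate / % |
|---|---|---|---|
| oak | 0.333 | 16 | 90 |
| oak | 0.833 | 21 | 75 |
| oak | 1.50 | 26 | 71 |
| oak | 2.50 | 34 | 66 |
| birch | 0.200 | 13 | 88 |
| birch | 0.417 | 21 | 81 |
| birch | 1.00 | 32 | 65 |
| birch | 2.50 | 43 | 54 |
| elm | 0.333 | 5 | 92 |
| elm | 0.833 | 11 | 85 |
| elm | 1.50 | 20 | 80 |
| elm | 2.50 | 29 | 73 |

(standard deviation of a reading: 2 percentage points)

1. amount of target in percent of the substrate charged, at 50 s, 2.0 min and 4.0 min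



We build our own reckoning in stages, starting with the main step alone and the other concentrations held at their charge, a pseudo-first-order picture. The first birch reading gives an exposure rate of 0.639 min⁻¹. Scaled to 3.00 equiv, this gives an exposure of 3.49 at 4.0 min, or 96.9% target.

Next comes the fading. By 2.50 min birch shows an exposure of 0.616, less than the 1.60 of a steady rate, and we read this as free catalyst being lost. For the flask we reckon an exposure at that time of 0.840.

Last comes the partner. We reckon it down by 18.9% of its charge at that time in the flask, against 20.9% read from the substrate in birch, and we make no correction.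

Oak gives the exposure at 50 s. For later times we assume a constant gain per logarithm of time, taken from the last two birch readings: 0.0920 per equivalent. Our course is 43.7%, 54.1% and 62.1%.

The forecast says 42%, 51% and 63%. That is lower than ours at 50 s and 2.0 min, and higher at 4.0 min. It adds: “The mechanism is uncertain, so the ranges are wide.”

The flask gives 38.3%, 53.6% and 64.1%.

    2 free catalyst → spent catalyst (k = 16.0 M⁻¹ s⁻¹)
    substrate + coupling partner + free catalyst → free catalyst + target (k = 290 M⁻² s⁻¹)

The forecast is within tolerance at each point. At 2.00 min free catalyst stands at 20.7% of its charge and spent catalyst at 79.3%. The 36% of substrate left in the flask at 4.00 min is an exposure per equivalent of 0.341. Carried to the oak run, the birch value 0.280 predicts 65.7% substrate at 2.50 min, and oak read 66%.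

The runs were computed for an exercise, noise included.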